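A percent yield of complex with two exchanged is a trap: it is taken against the starting complex charged, so it can sink as the charge grows while the amount in the flask stays much the same.

| flask | starting complex | incoming ligand | remark | time |
|---|---|---|---|---|
| blue | 14 mM | 30 mM | run made earlier |  |
| ochre | 57 mM | 30 mM | run made earlier |  |
| gamma | 10 mM | 30.0 mM |  | 1.0 h |
| delta | 20 mM | 30.0 mM |  | 1.0 h |
| zeta | 40 mM | 30.0 mM |  | 1.0 h |

- blue (time / min: complex with two exchanged / %): 10.0: 3.0; 20.0: 5.6; 30.0: 7.9; 40.0: 8.8
- ochre (time / min: complex with two exchanged / %): 10.0: 1.6; 20.0: 2.3; 30.0: 2.1; 40.0: 1.6

(scatter of a reading: 0.3 percentage points)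

- "hardly changes" means that all values lie within two and a half points (for a concentration: within two and a half percent of the largest)

1. [complex with two exchanged] at the end for gamma, delta, zeta, in this order
2. the shape of the row from first to last (falls, then rises / hardly changes / rises, then falls / rises all the way / falls all the way)

The ochre curve starts steeper than the blue one. Over the first reading, blue gains 0.0420 mM min⁻¹ and ochre 0.0912 mM min⁻¹. But ochre bends early: its highest reading, 2.3% at 20.0 min, is 1.31 mM, and its readings then sag to 1.6%, against a scatter of 0.3 percentage points. Its last three readings average 1.14 mM. Blue is still climbing at 40.0 min, where its 8.8% reads 1.23 mM. So ochre, with about 4.07 times blue's charge, reads an amount of like size.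

My own reckoning compares the two charges through the ligand margin, the incoming ligand charged minus the starting complex charged:

margin = incoming ligand charged − starting complex charged

Each starting complex needs one ligand for its first exchange, and the second exchange draws on what remains. The margin is 16.0 mM in blue and −27.0 mM in ochre. For the new flasks it is:

gamma 20.0 mM, delta 10.0 mM, zeta −10.0 mM

Zeta's margin is negative, as ochre's is, so incoming ligand is its limiting reagent, and at least 25.0% of its starting complex must stay unreacted. The margin gives that bound, not the row.

The forecast does give a row: 1.05 mM, 1.2 mM, 0.9 mM, so rises, then falls. Its ground is that “The ochre yield peaks and then falls, so the doubly exchanged complex is being consumed”.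

The flasks give 1.16 mM, 1.60 mM, 1.44 mM, so rises, then falls, with each value above the forecast's.

    starting complex + incoming ligand → leaving ligand + complex with one exchanged (k = 0.0440 M⁻¹ s⁻¹)
    complex with one exchanged + incoming ligand → leaving ligand + complex with two exchanged (k = 0.00920 M⁻¹ s⁻¹)
    complex with one exchanged → side product (k = 0.00120 s⁻¹)
    incoming ligand ⇌ dormant form (K = 0.250, k = 2.10 × 10⁻⁴ s⁻¹)

After 10.0 h, zeta holds 0% of its incoming ligand and 11.5 mM of starting complex, against 11.5 mM from the margin plus the extra ligand bound in complex with two exchanged. In gamma, the largest single effect on the end value among those tried comes from the step from complex with one exchanged to side product : without that step, gamma gives 3.18 mM instead of 1.16 mM. Delta's margin of 10.0 mM survives in its ledger: after 10.0 h, with starting complex at 0%, free ligand, dormant form and the second ligand in complex with two exchanged add up to 10.0 mM.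

Readings and results stem from a simulated flask with made-up constants; noise was put on by code.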